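If you take over this bench, the flask holds half of Wednesday's catalyst and otherwise repeats Wednesday's charge.

- Wednesday's: substrate 0.24 M; reagent 0.48 M; free catalyst 24 mM; run made earlier
- flask: substrate 0.24 M; reagent 0.480 M; free catalyst 12 mM; time 20 h

- Wednesday's (time / h: product / %): 0.500: 0.5; 1.00: 0.9; 1.50: 0.7; 2.50: 2.2; 3.00: 2.8; 4.00: 6.0

(scatter of a reading: 0.5 percentage points)

1. amount of product in percent of the substrate charged, at 2.0 h, 6.0 h, 12 h and 20 h

- what may be going on: reagent + free catalyst -> catalyst intermediate A; catalyst intermediate A <-> catalyst intermediate B; catalyst intermediate B -> by-product + catalyst intermediate C; substrate + catalyst intermediate C <-> catalyst intermediate D; catalyst intermediate D -> free catalyst + product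
- no earlier run changes the charge of free catalyst; that part of a forecast is a guess

In the proposed scheme, product appears at the last step, from catalyst intermediate D, so I take the rate as proportional to c(catalyst intermediate D). Each step carries one catalyst form, so I also take the rate as first order in the catalyst charge, which is a guess because no earlier run varies that charge. I carry the turnover rate (turnover frequency), meaning product formed per hour per catalyst charged. Wednesday's readings from 2.50 h to 4.00 h give 0.253 h⁻¹, a reading with the scatter stated above.

For this flask I halve Wednesday's 6.0 % at 4.00 h and add this turnover rate for the remaining hours, so when you come at 20 h I expect product near 23.3 %. Please add no catalyst to this flask, because the turnover rate counts per catalyst charged and the reckoning holds for that charge. The forecast gives 1 %, 5 %, 15 % and 28 % at 2.0 h, 6.0 h, 12 h and 20 h, on the ground that “halving the charge should roughly halve product at a given time”. My 23.3 % at 20 h is lower than the forecast's 28 %.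

The flask gives 0.806 %, 4.43 %, 10.1 % and 17.4 %.

    reagent + free catalyst → catalyst intermediate A (k = 0.770 M⁻¹ min⁻¹)
    catalyst intermediate A ⇌ catalyst intermediate B (K = 0.390, k = 0.0360 min⁻¹)
    catalyst intermediate B → by-product + catalyst intermediate C (k = 0.0410 min⁻¹)
    substrate + catalyst intermediate C ⇌ catalyst intermediate D (K = 5.90 M⁻¹, k = 0.200 M⁻¹ min⁻¹)
    catalyst intermediate D → free catalyst + product (k = 0.0100 min⁻¹)

At 20.0 h, catalyst intermediate D in this flask holds 30.2 % of the catalyst charged. Between 12 h and 20 h, the flask's own turnover rate averages 0.182 h⁻¹, lower than the 0.253 h⁻¹ read on Wednesday. The last step's constant, 0.010 min⁻¹, times that share of catalyst intermediate D gives 0.181 h⁻¹.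

The numbers in the tables come from a simulation for an exercise.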